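**Retrosynthetic overview**

1. Target 26 ← acetylation of hydroxy butenolide 25 ← acid-triggered acetonide loss and lactonization of alkylidene ester 23 ← Wittig olefination of (4R)-4-alkyl-2,2-dimethyl-1,3-dioxan-5-one 22; the butenolide is the last ring formed.
2. Key disconnection: the bond between the acetoxy-bearing carbon and its allylic CH2 neighbour, made by alkylating the RAMP-hydrazone azaenolate of 2,2-dimethyl-1,3-dioxan-5-one with the C20 allylic bromide 16, which already holds both E-olefins and the finished (Z)-alkylidene lactone.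
3. Enabling feature: the acetoxy carbon, butenolide C4 and the ring OCH2 (C5), with the two oxygens they carry, form an O–C–C–C–O array, i.e. a masked 1,3-dihydroxyacetone. A temporary 1,3-dioxan-5-one ring (not in the target) holds this unit at the ketone oxidation level, fixes the azaenolate geometry for auxiliary control of the (R) center, and is opened again when the butenolide closes.
4. Bromide 16 ← Z-selective Still–Gennari-type Horner–Wadsworth–Emmons union of (5S)-phosphono lactone 13 (ring and stereocenter from the chiral pool) with hydroxy aldehyde 4, made from (2E,6E)-farnesol by terminal epoxidation and cleavage.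
5. Ring order: γ-lactone (purchased ring, carried through), temporary dioxanone (purchased, removed in step 14), butenolide (closed in step 14).

Key step: step 11

Remark on the chemistry: the hydrazone C=N geometry (19, 21) and the C3 configuration of phosphonates 10–13 are left undefined because neither affects the outcome; the bromohydrin and epoxide centers of 2 and 3 are racemic and are excised in step 3.

**Route**

Step 1
Reactants: 1 (2E,6E)-farnesol
Product: 2 (2E,6E)-10-bromo-3,7,11-trimethyldodeca-2,6-diene-1,11-diol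
Conditions: NBS (1.1 equiv), THF/H2O 2:1, 0 °C
Reagents that add atoms: N-bromosuccinimide O=C1CCC(=O)N1Br; water O
Why: Terminal-selective bromohydrin formation, in which the coiled polyene exposes only the terminal trisubstituted olefin to NBS in aqueous THF and water opens the bromonium ion at the tertiary carbon; the new CHBr center is racemic and is destroyed in step 3.

Step 2
Reactants: 2 (2E,6E)-10-bromo-3,7,11-trimethyldodeca-2,6-diene-1,11-diol
Product: 3 (2E,6E)-9-(3,3-dimethyloxiran-2-yl)-3,7-dimethylnona-2,6-dien-1-ol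
Conditions: K2CO3, MeOH, rt
Reagents that add atoms: none
Why: Intramolecular Williamson closure of the bromohydrin alkoxide should give the terminal epoxide without touching the allylic alcohol or the E-olefins.

Step 3
Reactants: 3 (2E,6E)-9-(3,3-dimethyloxiran-2-yl)-3,7-dimethylnona-2,6-dien-1-ol
Product: 4 (4E,8E)-10-hydroxy-4,8-dimethyldeca-4,8-dienal
Conditions: H5IO6, THF/Et2O, 0 °C
Reagents that add atoms: none
Why: Periodic acid hydrates the trisubstituted epoxide and cleaves the resulting glycol in one flask (glycol cleavage), excising acetone and leaving both E-olefins and the allylic alcohol intact.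

Step 4
Reactants: 5 (5S)-5-(hydroxymethyl)oxolan-2-one
Product: 6 (2S)-5-oxooxolane-2-carbaldehyde
Conditions: Dess–Martin periodinane, CH2Cl2, 0 °C → rt; filtered through a short silica pad and used crude
Reagents that add atoms: none
Why: Dess–Martin oxidation under neutral, non-aqueous conditions should give the hydration-prone aldehyde without disturbing the stereocenter, which comes from the chiral pool.

Step 5
Reactants: 6 (2S)-5-oxooxolane-2-carbaldehyde
Product: 7 (5S)-5-(2-methylprop-1-en-1-yl)oxolan-2-one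
Conditions: iPrPPh3I, n-BuLi, THF, 0 °C; then 6, –78 °C → 0 °C
Reagents that add atoms: isopropyltriphenylphosphonium iodide CC(C)[P+](c1ccccc1)(c1ccccc1)c1ccccc1.[I-]
Why: Wittig olefination with the non-stabilized isopropylidene ylide, generated without excess base and added at low temperature, should react with the aldehyde much faster than with the lactone carbonyl and leave the α-oxygenated stereocenter intact.

Step 6
Reactants: 7 (5S)-5-(2-methylprop-1-en-1-yl)oxolan-2-one
Product: 10 (5S)-3-(diethoxyphosphoryl)-5-(2-methylprop-1-en-1-yl)oxolan-2-one, via lithium lactone enolate 8 (not isolated), via enol phosphate 9 (not isolated)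
Conditions: LiN(iPr)2 (1.1 equiv), THF, –78 °C; ClP(O)(OEt)2; then LiN(iPr)2 (2.2 equiv), –78 °C → 0 °C; aq. NH4Cl
Reagents that add atoms: diethyl chlorophosphate CCOP(=O)(Cl)OCC
Why: C-Phosphorylation of a lactone by O-phosphorylation of its enolate followed by base-induced 1,3-phosphoryl migration from oxygen to carbon (enol phosphate to phosphonate rearrangement); the C3 center is formed as an epimer mixture and is planarized in step 8.

Step 7
Reactants: 10 (5S)-3-(diethoxyphosphoryl)-5-(2-methylprop-1-en-1-yl)oxolan-2-one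
Product: 13 (5S)-3-[bis(2,2,2-trifluoroethoxy)phosphoryl]-5-(2-methylprop-1-en-1-yl)oxolan-2-one, via silyl phosphonate 11 (not isolated), via phosphonic dichloride 12 (not isolated)
Conditions: Me3SiBr, CH2Cl2, 0 °C → rt; evaporate; (COCl)2, DMF (cat.), CH2Cl2, 0 °C → rt; evaporate; CF3CH2OH, iPr2NEt, CH2Cl2, 0 °C
Reagents that add atoms: 2,2,2-trifluoroethanol OCC(F)(F)F
Why: Standard three-stage phosphonate ester exchange (silyl dealkylation, chlorination by the Vilsmeier reagent, re-esterification) that turns a diethyl phosphonate into its Still–Gennari-type analogue under anhydrous conditions the lactone should tolerate.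

Step 8
Reactants: 13 (5S)-3-[bis(2,2,2-trifluoroethoxy)phosphoryl]-5-(2-methylprop-1-en-1-yl)oxolan-2-one; 4 (4E,8E)-10-hydroxy-4,8-dimethyldeca-4,8-dienal
Product: 15 (3Z,5S)-3-[(4E,8E)-10-hydroxy-4,8-dimethyldeca-4,8-dien-1-ylidene]-5-(2-methylprop-1-en-1-yl)oxolan-2-one, via potassium phosphonate enolate 14 (not isolated)
Conditions: KN(SiMe3)2 (1.0 equiv), 18-crown-6, THF, –78 °C; then 4 (0.9 equiv), –78 °C
Reagents that add atoms: none
Why: Still–Gennari-type Horner–Wadsworth–Emmons olefination, in which the electron-poor phosphonate and the dissociated potassium enolate make addition irreversible and elimination fast, so the kinetic adduct should give the Z-alkylidene lactone (chain cis to the carbonyl) while the weakly basic enolate leaves the free allylic alcohol and the C5 center untouched.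

Step 9
Reactants: 15 (3Z,5S)-3-[(4E,8E)-10-hydroxy-4,8-dimethyldeca-4,8-dien-1-ylidene]-5-(2-methylprop-1-en-1-yl)oxolan-2-one
Product: 16 (3Z,5S)-3-[(4E,8E)-10-bromo-4,8-dimethyldeca-4,8-dien-1-ylidene]-5-(2-methylprop-1-en-1-yl)oxolan-2-one
Conditions: CBr4, PPh3, CH2Cl2, –20 °C → 0 °C; used at once
Reagents that add atoms: carbon tetrabromide BrC(Br)(Br)Br
Why: Appel bromination converts the primary allylic alcohol into the bromide under neutral conditions by SN2 displacement of the oxyphosphonium ion, without allylic transposition or loss of olefin geometry.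

Step 10
Reactants: 17 2,2-dimethyl-1,3-dioxan-5-one; 18 (R)-1-amino-2-(methoxymethyl)pyrrolidine (RAMP)
Product: 19 (2R)-N-(2,2-dimethyl-1,3-dioxan-5-ylidene)-2-(methoxymethyl)pyrrolidin-1-amine
Conditions: benzene, reflux (Dean–Stark)
Reagents that add atoms: none
Why: Hydrazone condensation of the reactive, symmetrical ketone with the hydrazine, which installs the purchased (R)-pyrrolidine stereocenter as the controlling element for step 11.

Step 11
Reactants: 19 (2R)-N-(2,2-dimethyl-1,3-dioxan-5-ylidene)-2-(methoxymethyl)pyrrolidin-1-amine; 16 (3Z,5S)-3-[(4E,8E)-10-bromo-4,8-dimethyldeca-4,8-dien-1-ylidene]-5-(2-methylprop-1-en-1-yl)oxolan-2-one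
Product: 21 (2R)-N-[(4R)-4-[(2E,6E,10Z)-3,7-dimethyl-10-[(5S)-5-(2-methylprop-1-en-1-yl)-2-oxooxolan-3-ylidene]deca-2,6-dien-1-yl]-2,2-dimethyl-1,3-dioxan-5-ylidene]-2-(methoxymethyl)pyrrolidin-1-amine, via lithium azaenolate 20 (not isolated)
Conditions: t-BuLi (1.0 equiv per 19), THF, –78 °C, 2 h; then 16 (0.85 equiv) in THF, –100 °C → –78 °C; pH 7 buffer
Reagents that add atoms: none
Why: t-BuLi removes one of the four equivalent α-protons to give the lithium azaenolate, whose C=C geometry is fixed by the temporary 1,3-dioxane ring and whose C–N geometry and lithium position are fixed by chelation to the methoxymethyl arm; SN2 attack on the primary allylic bromide then forms the bond between the future acetoxy carbon and the allylic CH2. The closest known reaction type is the SAMP/RAMP-hydrazone α-alkylation of 2,2-dimethyl-1,3-dioxan-5-one with alkyl and allyl halides. No ring is closed in this step. The new stereocenter is controlled by the (R)-pyrrolidine center of the auxiliary, which shields one face of the chelated azaenolate; by the uniform topicity of this auxiliary (the (S)-hydrazine gives (S)-4-alkyl dioxanones) the (R)-hydrazine should give the required (4R) center. The step needs alkylation at the primary carbon with retention of the E-olefin, secured by direct SN2 attack at the unhindered CH2Br terminus and not at the fully substituted allylic carbon, and chemoselectivity for the bromide over the lactone carbonyl, the alkylidene lactone as Michael acceptor and its γ-protons. This chemoselectivity should be secured by the temperature of –100 °C, by the much higher SN2 reactivity of a primary allylic bromide compared with a β-alkylated, α-branched acceptor, and by using no excess of t-BuLi.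

Step 12
Reactants: 21 (2R)-N-[(4R)-4-[(2E,6E,10Z)-3,7-dimethyl-10-[(5S)-5-(2-methylprop-1-en-1-yl)-2-oxooxolan-3-ylidene]deca-2,6-dien-1-yl]-2,2-dimethyl-1,3-dioxan-5-ylidene]-2-(methoxymethyl)pyrrolidin-1-amine
Product: 22 (4R)-4-[(2E,6E,10Z)-3,7-dimethyl-10-[(5S)-5-(2-methylprop-1-en-1-yl)-2-oxooxolan-3-ylidene]deca-2,6-dien-1-yl]-2,2-dimethyl-1,3-dioxan-5-one
Conditions: sat. aq. oxalic acid, Et2O, rt
Reagents that add atoms: water O
Why: Two-phase hydrazone hydrolysis with oxalic acid removes the recoverable auxiliary under conditions that should leave the acetonide and the α-alkoxy ketone stereocenter untouched.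

Step 13
Reactants: 22 (4R)-4-[(2E,6E,10Z)-3,7-dimethyl-10-[(5S)-5-(2-methylprop-1-en-1-yl)-2-oxooxolan-3-ylidene]deca-2,6-dien-1-yl]-2,2-dimethyl-1,3-dioxan-5-one
Product: 23 methyl (2E)-2-[(4R)-4-[(2E,6E,10Z)-3,7-dimethyl-10-[(5S)-5-(2-methylprop-1-en-1-yl)-2-oxooxolan-3-ylidene]deca-2,6-dien-1-yl]-2,2-dimethyl-1,3-dioxan-5-ylidene]acetate
Conditions: Ph3P=CHCO2Me, toluene, 50 °C
Reagents that add atoms: methyl (triphenylphosphoranylidene)acetate COC(=O)C=P(c1ccccc1)(c1ccccc1)c1ccccc1
Why: Wittig olefination of the activated α,α'-dialkoxy ketone with a stabilized ylide under base-free conditions, in which allylic 1,3-strain with the C4 substituent should steer the ester to the side of the unsubstituted ring CH2 (E-olefin) and the adjacent stereocenter is not epimerized.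

Step 14
Reactants: 23 methyl (2E)-2-[(4R)-4-[(2E,6E,10Z)-3,7-dimethyl-10-[(5S)-5-(2-methylprop-1-en-1-yl)-2-oxooxolan-3-ylidene]deca-2,6-dien-1-yl]-2,2-dimethyl-1,3-dioxan-5-ylidene]acetate
Product: 25 4-[(1R,3E,7E,11Z)-1-hydroxy-4,8-dimethyl-11-[(5S)-5-(2-methylprop-1-en-1-yl)-2-oxooxolan-3-ylidene]undeca-3,7-dien-1-yl]furan-2(5H)-one, via dihydroxy ester 24 (not isolated)
Conditions: AcOH/THF/H2O 3:1:1, 40 °C
Reagents that add atoms: none
Why: Mild acid hydrolysis of the acetonide frees the primary hydroxyl cis to the ester, which should lactonize spontaneously (5-exo-trig acyl transfer) to the 4-substituted butenolide and leave the secondary carbinol free.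

Step 15
Reactants: 25 4-[(1R,3E,7E,11Z)-1-hydroxy-4,8-dimethyl-11-[(5S)-5-(2-methylprop-1-en-1-yl)-2-oxooxolan-3-ylidene]undeca-3,7-dien-1-yl]furan-2(5H)-one
Product: 26 (1R,3E,7E,11Z)-4,8-dimethyl-11-[(5S)-5-(2-methylprop-1-en-1-yl)-2-oxooxolan-3-ylidene]-1-(5-oxo-2,5-dihydrofuran-3-yl)undeca-3,7-dien-1-yl acetate
Conditions: Ac2O, pyridine, 4-(dimethylamino)pyridine (cat.), CH2Cl2, 0 °C
Reagents that add atoms: acetic anhydride CC(=O)OC(C)=O
Why: Nucleophile-catalysed acetylation of the secondary alcohol with retention of configuration, under conditions too mild to deprotonate the butenolide, should give the target.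

**Compound list**

1 | (2E,6E)-farnesol | CC(C)=CCC/C(C)=C/CC/C(C)=C/CO | starting material
2 | (2E,6E)-10-bromo-3,7,11-trimethyldodeca-2,6-diene-1,11-diol | CC(C)(O)C(Br)CC/C(C)=C/CC/C(C)=C/CO | intermediate
3 | (2E,6E)-9-(3,3-dimethyloxiran-2-yl)-3,7-dimethylnona-2,6-dien-1-ol | CC1(C)OC1CC/C(C)=C/CC/C(C)=C/CO | intermediate
4 | (4E,8E)-10-hydroxy-4,8-dimethyldeca-4,8-dienal | O=CCC/C(C)=C/CC/C(C)=C/CO | intermediate
5 | (5S)-5-(hydroxymethyl)oxolan-2-one | OC[C@@H]1CCC(=O)O1 | starting material
6 | (2S)-5-oxooxolane-2-carbaldehyde | O=C[C@@H]1CCC(=O)O1 | intermediate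
7 | (5S)-5-(2-methylprop-1-en-1-yl)oxolan-2-one | CC(C)=C[C@@H]1CCC(=O)O1 | intermediate
8 | lithium (5S)-5-(2-methylprop-1-en-1-yl)-4,5-dihydrofuran-2-olate | CC(C)=C[C@@H]1CC=C(O[Li])O1 | intermediate (not isolated)
9 | diethyl (5S)-5-(2-methylprop-1-en-1-yl)-4,5-dihydrofuran-2-yl phosphate | CC(C)=C[C@@H]1CC=C(OP(=O)(OCC)OCC)O1 | intermediate (not isolated)
10 | (5S)-3-(diethoxyphosphoryl)-5-(2-methylprop-1-en-1-yl)oxolan-2-one | CC(C)=C[C@@H]1CC(C(=O)O1)P(=O)(OCC)OCC | intermediate
11 | bis(trimethylsilyl) [(5S)-5-(2-methylprop-1-en-1-yl)-2-oxooxolan-3-yl]phosphonate | CC(C)=C[C@@H]1CC(C(=O)O1)P(=O)(O[Si](C)(C)C)O[Si](C)(C)C | intermediate (not isolated)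
12 | [(5S)-5-(2-methylprop-1-en-1-yl)-2-oxooxolan-3-yl]phosphonic dichloride | CC(C)=C[C@@H]1CC(C(=O)O1)P(Cl)(Cl)=O | intermediate (not isolated)
13 | (5S)-3-[bis(2,2,2-trifluoroethoxy)phosphoryl]-5-(2-methylprop-1-en-1-yl)oxolan-2-one | CC(C)=C[C@@H]1CC(C(=O)O1)P(=O)(OCC(F)(F)F)OCC(F)(F)F | intermediate
14 | potassium (5S)-3-[bis(2,2,2-trifluoroethoxy)phosphoryl]-5-(2-methylprop-1-en-1-yl)-4,5-dihydrofuran-2-olate | CC(C)=C[C@@H]1CC(=C([O-])O1)P(=O)(OCC(F)(F)F)OCC(F)(F)F.[K+] | intermediate (not isolated)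
15 | (3Z,5S)-3-[(4E,8E)-10-hydroxy-4,8-dimethyldeca-4,8-dien-1-ylidene]-5-(2-methylprop-1-en-1-yl)oxolan-2-one | OC/C=C(\C)CC/C=C(\C)CC/C=C1/C[C@@H](C=C(C)C)OC1=O | intermediate
16 | (3Z,5S)-3-[(4E,8E)-10-bromo-4,8-dimethyldeca-4,8-dien-1-ylidene]-5-(2-methylprop-1-en-1-yl)oxolan-2-one | BrC/C=C(\C)CC/C=C(\C)CC/C=C1/C[C@@H](C=C(C)C)OC1=O | intermediate
17 | 2,2-dimethyl-1,3-dioxan-5-one | CC1(C)OCC(=O)CO1 | starting material
18 | (R)-1-amino-2-(methoxymethyl)pyrrolidine (RAMP) | COC[C@H]1CCCN1N | starting material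
19 | (2R)-N-(2,2-dimethyl-1,3-dioxan-5-ylidene)-2-(methoxymethyl)pyrrolidin-1-amine | COC[C@H]1CCCN1N=C1COC(C)(C)OC1 | intermediate
20 | lithium (2,2-dimethyl-4H-1,3-dioxin-5-yl)[(2R)-2-(methoxymethyl)pyrrolidin-1-yl]azanide | COC[C@H]1CCCN1N([Li])C1=COC(C)(C)OC1 | intermediate (not isolated)
21 | (2R)-N-[(4R)-4-[(2E,6E,10Z)-3,7-dimethyl-10-[(5S)-5-(2-methylprop-1-en-1-yl)-2-oxooxolan-3-ylidene]deca-2,6-dien-1-yl]-2,2-dimethyl-1,3-dioxan-5-ylidene]-2-(methoxymethyl)pyrrolidin-1-amine | COC[C@H]1CCCN1N=C1COC(C)(C)O[C@@H]1C/C=C(\C)CC/C=C(\C)CC/C=C1/C[C@@H](C=C(C)C)OC1=O | intermediate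
22 | (4R)-4-[(2E,6E,10Z)-3,7-dimethyl-10-[(5S)-5-(2-methylprop-1-en-1-yl)-2-oxooxolan-3-ylidene]deca-2,6-dien-1-yl]-2,2-dimethyl-1,3-dioxan-5-one | CC1(C)OCC(=O)[C@@H](C/C=C(\C)CC/C=C(\C)CC/C=C2/C[C@@H](C=C(C)C)OC2=O)O1 | intermediate
23 | methyl (2E)-2-[(4R)-4-[(2E,6E,10Z)-3,7-dimethyl-10-[(5S)-5-(2-methylprop-1-en-1-yl)-2-oxooxolan-3-ylidene]deca-2,6-dien-1-yl]-2,2-dimethyl-1,3-dioxan-5-ylidene]acetate | COC(=O)/C=C1\COC(C)(C)O[C@@H]1C/C=C(\C)CC/C=C(\C)CC/C=C1/C[C@@H](C=C(C)C)OC1=O | intermediate
24 | methyl (2E,4R,6E,10E,14Z)-4-hydroxy-3-(hydroxymethyl)-7,11-dimethyl-14-[(5S)-5-(2-methylprop-1-en-1-yl)-2-oxooxolan-3-ylidene]tetradeca-2,6,10-trienoate | COC(=O)/C=C(\CO)[C@H](O)C/C=C(\C)CC/C=C(\C)CC/C=C1/C[C@@H](C=C(C)C)OC1=O | intermediate (not isolated)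
25 | 4-[(1R,3E,7E,11Z)-1-hydroxy-4,8-dimethyl-11-[(5S)-5-(2-methylprop-1-en-1-yl)-2-oxooxolan-3-ylidene]undeca-3,7-dien-1-yl]furan-2(5H)-one | O[C@H](C/C=C(\C)CC/C=C(\C)CC/C=C1/C[C@@H](C=C(C)C)OC1=O)C1=CC(=O)OC1 | intermediate
26 | (1R,3E,7E,11Z)-4,8-dimethyl-11-[(5S)-5-(2-methylprop-1-en-1-yl)-2-oxooxolan-3-ylidene]-1-(5-oxo-2,5-dihydrofuran-3-yl)undeca-3,7-dien-1-yl acetate | CC(=O)O[C@H](C/C=C(\C)CC/C=C(\C)CC/C=C1/C[C@@H](C=C(C)C)OC1=O)C1=CC(=O)OC1 | target

**Step count and risks**

Total step count: 15. Longest linear sequence: 11 steps (steps 4–9 and 11–15, from 5).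

Steps most likely to fail:

1. Step 11. What may go wrong: conjugate addition of the azaenolate to the alkylidene lactone, acylation at the lactone carbonyl, or proton transfer from the lactone γ-CH2, each of which consumes the nucleophile before SN2 alkylation is complete. Fallback (sets out from 3 and 19, returns at 25): the alkylation is run before the lactone exists. Epoxy alcohol 3 is converted with CBr4/PPh3 into epoxy bromide F1, in which the future aldehyde is masked as an inert trisubstituted epoxide. Azaenolate 20 is alkylated with it as in step 11 to give epoxy hydrazone F2; oxalic acid cleavage as in step 12 gives epoxy ketone F3; Wittig olefination as in step 13 gives epoxy ester F4. H5IO6 in aqueous THF then cleaves the epoxide to the aldehyde and, being acidic, removes the acetonide so that the butenolide closes, giving hydroxy butenolide aldehyde F5. Still–Gennari-type olefination of F5 with enolate 14, as in step 8, installs the Z-alkylidene lactone last and returns to the route at 25.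

2. Step 8. What may go wrong: insufficient kinetic preference for the Z-adduct in the cyclic phosphonate series, so that olefin geometry erodes toward the more stable E-alkylidene lactone. Fallback (sets out from 4, returns at 15): the olefination is moved to an open-chain α-substituted Still–Gennari reagent, for which Z-selectivity is firmly established, and the lactone stereocenter and ring are made afterwards. Purchased mesityl oxide is converted by kinetic enolization (LiN(iPr)2, Me3SiCl, –78 °C) into silyl dienol ether F6 and brominated with NBS to bromo enone F7. Alkylation of the sodium salt (NaH, THF) of purchased methyl bis(2,2,2-trifluoroethyl)phosphonoacetate with F7 gives keto phosphonate F8. Its potassium enolate (KN(SiMe3)2, 18-crown-6, –78 °C) and aldehyde 4 should give Z-keto ester F9. Corey–Bakshi–Shibata reduction of the enone carbonyl, with the alkenyl group as the large substituent (BH3·SMe2, (R)-1-methyl-3,3-diphenyltetrahydro-1H,3H-pyrrolo[1,2-c][1,3,2]oxazaborole), should give (S)-hydroxy ester F10. This lactonizes on brief exposure to catalytic pyridinium p-toluenesulfonate and returns to the route at 15.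

3. Step 13. What may go wrong: poor control of the exocyclic olefin geometry, so that after acetonide removal the secondary hydroxyl closes the lactone in place of the primary one; or slow olefination of the hindered ketone with epimerization of the α-alkoxy center. Fallback (sets out from 22, returns at 25): the ring oxygen is chosen before the olefin is made. Aqueous acetic acid removes the acetonide from 22 to give dihydroxy ketone F11. Its primary hydroxyl is esterified selectively with (diethoxyphosphoryl)acetic acid (N,N'-dicyclohexylcarbodiimide, CH2Cl2, –20 °C) to give phosphonoacetate F12. Intramolecular Horner–Wadsworth–Emmons reaction (LiCl, iPr2NEt, MeCN, 0 °C) then closes the butenolide through the ester tether, so that only the 4-substituted furanone 25 can form.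

**Further compounds**

F1 | step 11 | (2E,6E)-1-bromo-9-(3,3-dimethyloxiran-2-yl)-3,7-dimethylnona-2,6-diene | CC1(C)OC1CC/C(C)=C/CC/C(C)=C/CBr
F2 | step 11 | (2R)-N-[(4R)-4-[(2E,6E)-9-(3,3-dimethyloxiran-2-yl)-3,7-dimethylnona-2,6-dien-1-yl]-2,2-dimethyl-1,3-dioxan-5-ylidene]-2-(methoxymethyl)pyrrolidin-1-amine | COC[C@H]1CCCN1N=C1COC(C)(C)O[C@@H]1C/C=C(\C)CC/C=C(\C)CCC1OC1(C)C
F3 | step 11 | (4R)-4-[(2E,6E)-9-(3,3-dimethyloxiran-2-yl)-3,7-dimethylnona-2,6-dien-1-yl]-2,2-dimethyl-1,3-dioxan-5-one | CC1(C)OCC(=O)[C@@H](C/C=C(\C)CC/C=C(\C)CCC2OC2(C)C)O1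
F4 | step 11 | methyl (2E)-2-[(4R)-4-[(2E,6E)-9-(3,3-dimethyloxiran-2-yl)-3,7-dimethylnona-2,6-dien-1-yl]-2,2-dimethyl-1,3-dioxan-5-ylidene]acetate | COC(=O)/C=C1\COC(C)(C)O[C@@H]1C/C=C(\C)CC/C=C(\C)CCC1OC1(C)C
F5 | step 11 | (4E,8E,11R)-11-hydroxy-4,8-dimethyl-11-(5-oxo-2,5-dihydrofuran-3-yl)undeca-4,8-dienal | O[C@H](C/C=C(\C)CC/C=C(\C)CCC=O)C1=CC(=O)OC1
F6 | step 8 | 4-methyl-2-[(trimethylsilyl)oxy]penta-1,3-diene | CC(C)=CC(=C)O[Si](C)(C)C
F7 | step 8 | 1-bromo-4-methylpent-3-en-2-one | CC(C)=CC(=O)CBr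
F8 | step 8 | methyl 2-[bis(2,2,2-trifluoroethoxy)phosphoryl]-6-methyl-4-oxohept-5-enoate | COC(=O)C(CC(=O)C=C(C)C)P(=O)(OCC(F)(F)F)OCC(F)(F)F
F9 | step 8 | methyl (2Z,6E,10E)-12-hydroxy-6,10-dimethyl-2-(4-methyl-2-oxopent-3-en-1-yl)dodeca-2,6,10-trienoate | COC(=O)/C(CC(=O)C=C(C)C)=C\CC/C(C)=C/CC/C(C)=C/CO
F10 | step 8 | methyl (2Z,6E,10E)-12-hydroxy-2-[(2S)-2-hydroxy-4-methylpent-3-en-1-yl]-6,10-dimethyldodeca-2,6,10-trienoate | COC(=O)/C(C[C@H](O)C=C(C)C)=C\CC/C(C)=C/CC/C(C)=C/CO
F11 | step 13 | (3R,5E,9E,13Z)-1,3-dihydroxy-6,10-dimethyl-13-[(5S)-5-(2-methylprop-1-en-1-yl)-2-oxooxolan-3-ylidene]trideca-5,9-dien-2-one | OCC(=O)[C@H](O)C/C=C(\C)CC/C=C(\C)CC/C=C1/C[C@@H](C=C(C)C)OC1=O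
F12 | step 13 | (3R,5E,9E,13Z)-3-hydroxy-6,10-dimethyl-13-[(5S)-5-(2-methylprop-1-en-1-yl)-2-oxooxolan-3-ylidene]-2-oxotrideca-5,9-dien-1-yl (diethoxyphosphoryl)acetate | CCOP(=O)(OCC)CC(=O)OCC(=O)[C@H](O)C/C=C(\C)CC/C=C(\C)CC/C=C1/C[C@@H](C=C(C)C)OC1=O
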